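## The problem

Compound 18 is a depsidone. Ring A and ring B are joined twice, by a diaryl ether oxygen and, ortho to it on each ring, by an aryl ester, so that a seven-membered dioxepinone (ring C) lies between them; a 2,2-dimethyl-2H-pyran (ring D) is fused to ring A. Ring A carries six different substituents in the order prenyl (a1), free hydroxyl (a2), pyran oxygen (a3), pyran vinyl carbon (a4), lactone oxygen (a5) and ether oxygen (a6). Ring B is a 3-prenylphloroglucinol carboxylic acid held through its carboxyl group and its 2-oxygen. There is no stereocentre, so the difficulty is regiochemical: the four oxygens of ring A must each receive a different partner, and the ether joins two carbons that each have two ortho substituents. The fragile groups are the two prenyl olefins and the chromene double bond (no hydrogenation, strong acid or electrophilic halogen), the aryl ester (hydroxide, alkoxide), the electron-rich phenols and hydroquinones (air), and the 2,4,6-trioxygenated benzoic acid (decarboxylation in acid). The enabling feature is that a1 and a4 are para, both carry a five-carbon isoprenoid unit (ring D is a prenyl group closed onto the a3 oxygen), and the four carbons between them all bear oxygen. At the quinone oxidation level ring A is therefore 2,5-dihydroxy-3,6-diprenyl-1,4-benzoquinone 6, whose two identical halves (a prenyl-bearing carbon followed by two oxygenated carbons) are the skeleton of the α-keto ester 4. In 6 the oxygens are already sorted in pairs, vinylogous acid hydroxyl against quinone carbonyl, and the later steps use this.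

## Retrosynthesis

18 from 17. The two ring B hydroxyls are masked as methoxymethyl ethers; only two acetal C–O bonds are cut. The group must survive carbonate, a thermal Claisen rearrangement, hot alkali, dithionite and a carbodiimide, and must leave without hydrogenation (olefins) or fluoride and base (lactone). Benzyl and silyl ethers fail one of these tests. The forward step asks for dilute acid that spares the prenyl phenols and the chromene.

17 from 15 through 16. The ester C–O bond of ring C is cut. Closing the ether last would need substitution at an unactivated, doubly ortho-substituted arene carbon, whereas closing the ester last is an ordinary acylation. The a5 oxygen is a quinone carbonyl in 15; reduction to hydroquinone 16 unveils it next to the acid. Of the two hydroquinone hydroxyls only the one ortho to the ether bridge can reach the carboxyl group, so the ring size fixes the regiochemistry.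

15 from 8 and 14. The a6–O ether bond is cut, dividing the molecule into its two rings. At the quinone level a6 is the β-carbon of a vinylogous acyl chloride, so the hindered ether forms by addition–elimination near room temperature instead of a hot copper-mediated coupling. The forward step asks that the phenoxide of 14 attack the chlorine-bearing carbon of 8 and nothing else.

8 from 7 from 6. The C–Cl bond goes back to the vinylogous acid hydroxyl, and ring D goes back to a prenyl group and its neighbouring oxygen. The symmetry of 6 makes its two prenyl groups and two vinylogous acids equivalent, and closure onto either flanking oxygen gives the same pyran 7 after tautomerism of the remaining hydroxyquinone. Chlorination then marks the one remaining hydroxyl as the future ether site. The price is that the cyclisation must be stopped after one of two equivalent groups has reacted.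

6 from two molecules of 4. Two ring C–C bonds are cut, each between a prenyl-bearing carbon and the oxygenated carbon that was an ester carbonyl. This replaces a hexasubstituted benzene by one acyclic C8 keto ester that is its own reaction partner. Stepwise prenylation of a preformed tetraoxygenated benzene would need several directed metalations and an oxidation. The forward reaction asks that the enolate of 4 choose the ester (Claisen) over the ketone (aldol) of a second molecule, twice.

4 from 1 and 2 through 3. The bond between the ketone carbon and the chain is cut; bromide 1 as its Grignard reagent 3 acylates diethyl oxalate 2 once at low temperature.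

14 from 13, 12, 11, 10 and 9. The acid 14 comes from methyl ester 13 by saponification before the coupling, because hydroxide would later cleave the aryloxyquinone. The prenyl group of 13 is an allyl group (12) extended by cross-metathesis, and the allyl group is delivered to C3 by Claisen rearrangement of allyl ether 11. This places the carbon substituent and returns the free phenol in one step, so direct C-prenylation of a phloroglucinol and its regiochemical ambiguity are avoided. Ether 11 comes from 10, the bis(methoxymethyl) ether that the symmetric, commercial methyl 2,4,6-trihydroxybenzoate 9 gives selectively.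

## Roads not taken

Alternative 1: The cut is through the ether bond and the aryl–carboxyl bond of ring B together. A ring A phenol, 5-(allyloxy)-8-(methoxymethoxy)-2,2-dimethyl-7-prenyl-2H-chromen-6-ol A1, would add as its phenoxide to the aryne set free by CsF from silyl triflate A2. The resulting ortho aryl anion would capture CO2 to give diaryl ether acid A3.
- Merits: ether and carboxyl group are installed in one operation, ring B needs no preformed benzoic acid, and ring A stays at the arene level, so no air-sensitive hydroquinone is handled. The ring B oxygen next to the aryne also directs the phenoxide to the correct carbon. In convergence at the coupling stage this road is better than the chosen one.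
- Weak points: A1 is a fully differentiated hexasubstituted phenol with three different oxygen substituents, and making it is the real problem of ring A, left unsolved. The phenoxide is flanked on both sides, so protonation of the aryl anion can outrun CO2 capture. A2 needs its own multistep synthesis, and a deallylation is added before lactonisation.
- Comparison: the chosen plan sets against this a ring A made in two steps whose oxygens are differentiated by their own reactivity.

Alternative 2: The cut is through ring A itself. A squarate-derived 4-hydroxycyclobutenone A4, carrying the prenyl group, the ring B aryloxy group and a 2,2-dimethyl-3,4-dihydro-2H-pyran-5-yl group, would open on heating to a dienylketene. Its 6π electrocyclisation would give the chroman hydroquinone A5.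
- Merits: every substituent of ring A is placed by sequential additions to the four-membered ring, so nothing is statistical. In regiochemical certainty this road is better than the chosen desymmetrisation of 6.
- Weak points: A5 has a saturated pyran, so a late dehydrogenation must be done on an electron-rich hydroquinone that the oxidant attacks first. Prenyl organometallics add to squarates with allylic transposition. The hindered ring B phenol must be attached to the squarate by vinylogous ester exchange. The tert-butyl ester needs acid strong enough to endanger prenyl groups and chromene.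
- Comparison: the chosen plan sets against it a much shorter access to ring A, ring D formed directly at the chromene oxidation level, and a statistical mixture that separates by acidity with recovery of 6.

Alternative 3: The cut is the same lactone C–O bond as in the chosen plan, but made at a C–H carbon. Diaryl ether acid A6, with a free ring A phenol and hydrogen at a5, would be oxidised by PhI(OAc)2, and the carboxyl group would attack the para carbon to give A7, which is the same compound as 17.
- Merits: ring A needs one oxygen less, no quinone-to-hydroquinone switch is made at the coupled stage, and the endgame is shared. In handling this road is better.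
- Weak points: A6 needs a different ring A and an ether coupling at the arene level, between two doubly ortho-substituted carbons. The oxidant meets a chromene, two prenyl groups and two electron-rich rings. The carboxylate must reach the para position through a seven-membered transition state in competition with acetate, solvent or water, whereas closure to five-membered spirolactones is the usual outcome of such oxidations.
- Comparison: the chosen plan has the a5 oxygen in place from the quinone and closes the same bond by plain acyl activation; it has to set against this road the redox handling of 15 and 16.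

Key step: step 2

Assumption: hydroxyquinones 6 and 7 are drawn as para-quinone tautomers; their ortho-quinone tautomers interconvert by proton transfer and lead to the same products. The target has no stereocentre; intermediate 5 has one labile centre and is racemic.

## Route

Step 1
Reactants: 1 5-bromo-2-methylpent-2-ene; 2 diethyl oxalate
Product: 4 ethyl 6-methyl-2-oxohept-5-enoate, via (4-methylpent-3-enyl)magnesium bromide 3 (not isolated)
Conditions: Mg, THF, 20–40 °C; then added to 2 (2 equiv), THF, −78 °C; 1 M HCl
Reagents that add atoms: none
Why: Grignard acylation with a dialkyl oxalate; with the oxalate in excess at −78 °C the tetrahedral magnesium alkoxide persists until the quench, so neither the new ketone nor the second ester is attacked.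

Step 2
Reactants: 4 ethyl 6-methyl-2-oxohept-5-enoate (two molecules)
Product: 6 2,5-dihydroxy-3,6-bis(3-methylbut-2-enyl)-1,4-benzoquinone, via acyclic triketo ester 5 (not isolated)
Conditions: NaOEt (1.2 equiv per 4), EtOH/Et2O, 0 °C to reflux; then 2 M HCl
Reagents that add atoms: none
Why: Ethoxide forms the enolate at the CH2 group next to the ketone of 4, which displaces ethoxide from the ester of a second molecule to give 5; the other CH2 of 5 then attacks the remaining ester in the same way and closes ring A. The closest known reaction type is the base-mediated self-condensation of α-keto esters to 3,6-dialkyl-2,5-dihydroxy-1,4-benzoquinones, a double Claisen (Dieckmann-type) condensation. The ring closes in the 6-(enolendo)-exo-trig mode, by acyl substitution at an ester carbonyl lying outside the forming ring. The resulting cyclohexane-1,2,4,5-tetraone enolises to the dihydroxyquinone without change of oxidation state, and no stereocentre is formed. The selectivity needed is Claisen attack on the ester over aldol attack on the more electrophilic ketone. Aldol adducts can revert under the equilibrating alkoxide conditions, while the doubly condensed product is removed as its twofold vinylogous carboxylate dianion, which makes the sequence irreversible. Because the substrate is its own partner there is no cross-selectivity problem, and only the head-to-tail union can give a six-membered ring. The prenyl olefins are inert to alkoxide.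

Step 3
Reactants: 6 2,5-dihydroxy-3,6-bis(3-methylbut-2-enyl)-1,4-benzoquinone
Product: 7 6-hydroxy-2,2-dimethyl-7-(3-methylbut-2-enyl)-2H-chromene-5,8-dione
Conditions: DDQ (0.95 equiv, slow addition), PhMe, 20 °C; unreacted 6 recycled
Reagents that add atoms: none
Why: DDQ abstracts hydride from the ring-bound CH2 of one prenyl group and the resulting quinone methide closes onto the flanking oxygen by oxa-6π electrocyclisation, the known oxidative cyclisation of prenyl hydroxyquinones of the lapachol type. Closure on either flanking oxygen gives the same compound after tautomerism, and less than one equivalent of oxidant limits the second cyclisation.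

Step 4
Reactants: 7 6-hydroxy-2,2-dimethyl-7-(3-methylbut-2-enyl)-2H-chromene-5,8-dione
Product: 8 6-chloro-2,2-dimethyl-7-(3-methylbut-2-enyl)-2H-chromene-5,8-dione
Conditions: (COCl)2 (1.2 equiv), DMF (cat.), CH2Cl2, 0 °C, N2 sweep
Reagents that add atoms: oxalyl chloride, ClC(=O)C(=O)Cl
Why: Vilsmeier-type deoxychlorination of a vinylogous carboxylic acid (hydroxyquinone to chloroquinone) by O-activation and addition–elimination of chloride; the para-quinone chloride is the thermodynamic product, and sweeping out HCl at 0 °C protects the olefins.

Step 5
Reactants: 9 methyl 2,4,6-trihydroxybenzoate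
Product: 10 methyl 2-hydroxy-4,6-bis(methoxymethoxy)benzoate
Conditions: MOMCl (2.2 equiv), i-Pr2NEt, CH2Cl2, 0 °C to rt
Reagents that add atoms: chloromethyl methyl ether, COCCl
Why: O-alkylation of the para and one ortho phenol; the last ortho hydroxyl is hydrogen-bonded to the ester carbonyl and is not alkylated under amine base, and the symmetry of 9 makes the two ortho positions equivalent.

Step 6
Reactants: 10 methyl 2-hydroxy-4,6-bis(methoxymethoxy)benzoate
Product: 11 methyl 2-(allyloxy)-4,6-bis(methoxymethoxy)benzoate
Conditions: allyl bromide, K2CO3, DMF, 50 °C
Reagents that add atoms: allyl bromide, C=CCBr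
Why: Williamson etherification of the single free (chelated) phenol under carbonate in a dipolar solvent.

Step 7
Reactants: 11 methyl 2-(allyloxy)-4,6-bis(methoxymethoxy)benzoate
Product: 12 methyl 3-allyl-2-hydroxy-4,6-bis(methoxymethoxy)benzoate
Conditions: PhNEt2, 195 °C, sealed tube
Reagents that add atoms: none
Why: Aromatic Claisen rearrangement; the other ortho position bears the ester, so the [3,3] shift can only reach C3, and tautomerisation returns the phenol at the future ether site. The acetals tolerate the basic thermal medium.

Step 8
Reactants: 12 methyl 3-allyl-2-hydroxy-4,6-bis(methoxymethoxy)benzoate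
Product: 13 methyl 2-hydroxy-4,6-bis(methoxymethoxy)-3-(3-methylbut-2-enyl)benzoate
Conditions: 2-methylbut-2-ene (excess), second-generation Grubbs catalyst RuCl2(=CHPh)(PCy3)(H2IMes) (3 mol %), CH2Cl2, 40 °C
Reagents that add atoms: 2-methylbut-2-ene, CC=C(C)C
Why: Olefin cross-metathesis of a terminal allyl arene with 2-methylbut-2-ene, the standard allyl-to-prenyl conversion; the excess olefin suppresses homodimerisation and propene escapes.

Step 9
Reactants: 13 methyl 2-hydroxy-4,6-bis(methoxymethoxy)-3-(3-methylbut-2-enyl)benzoate
Product: 14 2-hydroxy-4,6-bis(methoxymethoxy)-3-(3-methylbut-2-enyl)benzoic acid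
Conditions: KOH (6 equiv), MeOH/H2O, 70 °C; then 1 M HCl, 0 °C, to pH 4
Reagents that add atoms: potassium hydroxide, [K+].[OH-]
Why: Saponification by acyl–oxygen cleavage; acetals and prenyl group are inert to hot alkali, and cold acidification only to pH 4 avoids decarboxylation and acetal loss.

Step 10
Reactants: 14 2-hydroxy-4,6-bis(methoxymethoxy)-3-(3-methylbut-2-enyl)benzoic acid; 8 6-chloro-2,2-dimethyl-7-(3-methylbut-2-enyl)-2H-chromene-5,8-dione
Product: 15 2-{[2,2-dimethyl-7-(3-methylbut-2-enyl)-5,8-dioxo-5,8-dihydro-2H-chromen-6-yl]oxy}-4,6-bis(methoxymethoxy)-3-(3-methylbut-2-enyl)benzoic acid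
Conditions: Cs2CO3 (2.5 equiv), DMF, 0 °C to rt, Ar; aq. NaH2PO4 work-up
Reagents that add atoms: none
Why: Addition–elimination of a phenoxide at a chloroquinone (vinylogous acyl chloride); the dianion of 14 reacts through its far more basic phenoxide, and attack through the carboxylate would lead to the same ether by Smiles rearrangement. Chloride is the only good leaving group on 8.

Step 11
Reactants: 15 2-{[2,2-dimethyl-7-(3-methylbut-2-enyl)-5,8-dioxo-5,8-dihydro-2H-chromen-6-yl]oxy}-4,6-bis(methoxymethoxy)-3-(3-methylbut-2-enyl)benzoic acid
Product: 17 bis(methoxymethyl) ether of the target depsidone (both ring B hydroxyls protected), via hydroquinone acid 16 (not isolated)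
Conditions: Na2S2O4, EtOAc/H2O, rt, Ar; then DCC, DMAP (cat.), CH2Cl2 (0.005 M), 0 °C to rt
Reagents that add atoms: none
Why: Dithionite reduces the quinone to hydroquinone 16, which is lactonised with the carbodiimide-activated acid (Steglich-type closure, the usual way to close depsidone seco acids). Only the C5 hydroxyl, ortho to the ether oxygen, can reach the acyl group (seven-membered ring); the C8 hydroxyl is meta to the bridge, and dilution suppresses intermolecular esters.

Step 12
Reactants: 17 bis(methoxymethyl) ether of the target depsidone
Product: 18 target depsidone CNP0263700.0 (lactone between the carboxyl group and the chromene 5-OH of 2-{[5,8-dihydroxy-2,2-dimethyl-7-prenyl-2H-chromen-6-yl]oxy}-4,6-dihydroxy-3-prenylbenzoic acid)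
Conditions: 2 M HCl (aq.), THF, 40 °C
Reagents that add atoms: none
Why: Acid hydrolysis of the two aryl methoxymethyl acetals; the lactone carbonyl lies between two ortho substituents and resists acyl–oxygen hydrolysis, and dilute aqueous acid at 40 °C is milder than the conditions that cyclise ortho-prenyl phenols to chromans or hydrate the chromene.

## Compound list

1 | 5-bromo-2-methylpent-2-ene | CC(C)=CCCBr | starting material
2 | diethyl oxalate | CCOC(=O)C(=O)OCC | starting material
3 | (4-methylpent-3-enyl)magnesium bromide | CC(C)=CCC[Mg]Br | intermediate (not isolated)
4 | ethyl 6-methyl-2-oxohept-5-enoate | CCOC(=O)C(=O)CCC=C(C)C | intermediate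
5 | ethyl 9-methyl-3-(3-methylbut-2-enyl)-2,4,5-trioxodec-8-enoate (racemic, labile centre) | CCOC(=O)C(=O)C(CC=C(C)C)C(=O)C(=O)CCC=C(C)C | intermediate (not isolated)
6 | 2,5-dihydroxy-3,6-bis(3-methylbut-2-enyl)-1,4-benzoquinone | CC(C)=CCC1=C(O)C(=O)C(CC=C(C)C)=C(O)C1=O | intermediate
7 | 6-hydroxy-2,2-dimethyl-7-(3-methylbut-2-enyl)-2H-chromene-5,8-dione | CC1(C)C=CC2=C(O1)C(=O)C(CC=C(C)C)=C(O)C2=O | intermediate
8 | 6-chloro-2,2-dimethyl-7-(3-methylbut-2-enyl)-2H-chromene-5,8-dione | CC1(C)C=CC2=C(O1)C(=O)C(CC=C(C)C)=C(Cl)C2=O | intermediate
9 | methyl 2,4,6-trihydroxybenzoate | COC(=O)c1c(O)cc(O)cc1O | starting material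
10 | methyl 2-hydroxy-4,6-bis(methoxymethoxy)benzoate | COC(=O)c1c(O)cc(OCOC)cc1OCOC | intermediate
11 | methyl 2-(allyloxy)-4,6-bis(methoxymethoxy)benzoate | COC(=O)c1c(OCC=C)cc(OCOC)cc1OCOC | intermediate
12 | methyl 3-allyl-2-hydroxy-4,6-bis(methoxymethoxy)benzoate | COC(=O)c1c(O)c(CC=C)c(OCOC)cc1OCOC | intermediate
13 | methyl 2-hydroxy-4,6-bis(methoxymethoxy)-3-(3-methylbut-2-enyl)benzoate | COC(=O)c1c(O)c(CC=C(C)C)c(OCOC)cc1OCOC | intermediate
14 | 2-hydroxy-4,6-bis(methoxymethoxy)-3-(3-methylbut-2-enyl)benzoic acid | OC(=O)c1c(O)c(CC=C(C)C)c(OCOC)cc1OCOC | intermediate
15 | 2-{[2,2-dimethyl-7-(3-methylbut-2-enyl)-5,8-dioxo-5,8-dihydro-2H-chromen-6-yl]oxy}-4,6-bis(methoxymethoxy)-3-(3-methylbut-2-enyl)benzoic acid | CC1(C)C=CC2=C(O1)C(=O)C(CC=C(C)C)=C(Oc1c(CC=C(C)C)c(OCOC)cc(OCOC)c1C(=O)O)C2=O | intermediate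
16 | 2-{[5,8-dihydroxy-2,2-dimethyl-7-(3-methylbut-2-enyl)-2H-chromen-6-yl]oxy}-4,6-bis(methoxymethoxy)-3-(3-methylbut-2-enyl)benzoic acid | CC1(C)C=Cc2c(O1)c(O)c(CC=C(C)C)c(Oc1c(CC=C(C)C)c(OCOC)cc(OCOC)c1C(=O)O)c2O | intermediate (not isolated)
17 | bis(methoxymethyl) ether of the target depsidone (lactone of 16 through the chromene 5-OH) | CC(C)=CCc1c(O)c2c(c3c1Oc1c(CC=C(C)C)c(OCOC)cc(OCOC)c1C(=O)O3)C=CC(C)(C)O2 | intermediate
18 | target depsidone CNP0263700.0 | CC(C)=CCc1c(O)c2c(c3c1Oc1c(CC=C(C)C)c(O)cc(O)c1C(=O)O3)C=CC(C)(C)O2 | target

## Step count and risks

Total: 12 steps. Longest linear sequence: 8 steps (9 to 18, steps 5–12). The ring A branch (steps 1–4) joins at step 10.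

Step 2 (key step). The enolate of 4 may add to the ketone of a second molecule and the aldol alkoxide may then lactonise onto the ester (isotetronic acid formation), or oligomerise, before the Claisen pathway reaches the dianion. Fallback: one ring bond is preformed so that the only electrophile offered is a non-enolisable oxalate. It sets out from 1 (as Grignard reagent 3) and 2. Two equivalents of 3 with N,N'-dimethoxy-N,N'-dimethyloxamide give the 1,2-diketone 2,11-dimethyldodeca-2,10-diene-6,7-dione F1. Crossed double Claisen condensation of F1 with excess 2 under NaOEt closes the same ring and comes back to the route at 6.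

Step 3. The second prenyl group of 7 is as reactive as the first, so over-oxidation to the bis-pyran and incomplete conversion of 6 occur together in a statistical mixture. The separation relies on acidity: 6 is a diacid, 7 a monoacid and the bis-pyran neutral. Fallback from 6: both hydroxyls are chlorinated with oxalyl chloride and DMF to 2,5-dichloro-3,6-bis(3-methylbut-2-enyl)-1,4-benzoquinone F2. One equivalent of NaOH in aqueous THF at 0 °C then hydrolyses one chloride to 2-chloro-5-hydroxy-3,6-bis(3-methylbut-2-enyl)-1,4-benzoquinone F3, whose anion resists a second hydrolysis. DDQ cyclises the only enol-activated prenyl group and comes back at 8. The cost is that closure on the carbonyl oxygen now gives an ortho-quinone isomer that cannot converge.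

Step 10. Electron transfer from the electron-rich dianion to the quinone may compete with substitution, attack at the doubly flanked carbon may be slow, and the free acid may decarboxylate on handling. Fallback from 14: carboxylate alkylation (allyl bromide, KHCO3, DMF) gives allyl 2-hydroxy-4,6-bis(methoxymethoxy)-3-(3-methylbut-2-enyl)benzoate F4. Its less reducing monoanion is coupled with 8 (K2CO3, DMF) to the allyl ester of 15 F5. Na2S2O4 reduces this to the allyl ester of 16 F6, and Pd(PPh3)4 (zerovalent palladium) with morpholine under argon removes the allyl group, coming back at 16 for the carbodiimide closure of step 11.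

Step 11. The hydroquinone may reoxidise in air before acylation, the hindered O-acylisourea may rearrange to an N-acylurea, and intermolecular esterification may compete. Fallback from 15: the acid is activated while no nucleophile is present, with pentafluorophenol and DCC, to the pentafluorophenyl ester of 15 F7. Na2S2O4 reduction in the presence of NaHCO3 then sets the C5 phenol free next to the active ester, and lactonisation comes back at 17.

Step 12. Acid may add a phenol hydroxyl to the neighbouring prenyl double bond (chroman formation) or hydrate the chromene before both acetals are gone. Fallback from 17: TMSOTf and 2,2'-bipyridyl in CH2Cl2 at 0 °C exchange the aryl methoxymethyl ethers for silyl ethers without Brønsted acid and silylate the free phenol, giving the tris(trimethylsilyl) ether of the target F8. Water at neutral pH hydrolyses F8 and comes back at 18.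

## Further compounds

F1 | step 2 | 2,11-dimethyldodeca-2,10-diene-6,7-dione | CC(C)=CCCC(=O)C(=O)CCC=C(C)C
F2 | step 3 | 2,5-dichloro-3,6-bis(3-methylbut-2-enyl)-1,4-benzoquinone | CC(C)=CCC1=C(Cl)C(=O)C(CC=C(C)C)=C(Cl)C1=O
F3 | step 3 | 2-chloro-5-hydroxy-3,6-bis(3-methylbut-2-enyl)-1,4-benzoquinone | CC(C)=CCC1=C(Cl)C(=O)C(CC=C(C)C)=C(O)C1=O
F4 | step 10 | allyl 2-hydroxy-4,6-bis(methoxymethoxy)-3-(3-methylbut-2-enyl)benzoate | C=CCOC(=O)c1c(O)c(CC=C(C)C)c(OCOC)cc1OCOC
F5 | step 10 | allyl ester of 15 | CC1(C)C=CC2=C(O1)C(=O)C(CC=C(C)C)=C(Oc1c(CC=C(C)C)c(OCOC)cc(OCOC)c1C(=O)OCC=C)C2=O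
F6 | step 10 | allyl ester of 16 | CC1(C)C=Cc2c(O1)c(O)c(CC=C(C)C)c(Oc1c(CC=C(C)C)c(OCOC)cc(OCOC)c1C(=O)OCC=C)c2O
F7 | step 11 | pentafluorophenyl ester of 15 | CC1(C)C=CC2=C(O1)C(=O)C(CC=C(C)C)=C(Oc1c(CC=C(C)C)c(OCOC)cc(OCOC)c1C(=O)Oc1c(F)c(F)c(F)c(F)c1F)C2=O
F8 | step 12 | tris(trimethylsilyl) ether of the target | CC(C)=CCc1c(O[Si](C)(C)C)c2c(c3c1Oc1c(CC=C(C)C)c(O[Si](C)(C)C)cc(O[Si](C)(C)C)c1C(=O)O3)C=CC(C)(C)O2
A1 | alternative 1 | 5-(allyloxy)-8-(methoxymethoxy)-2,2-dimethyl-7-(3-methylbut-2-enyl)-2H-chromen-6-ol | CC(C)=CCc1c(OCOC)c2OC(C)(C)C=Cc2c(OCC=C)c1O
A2 | alternative 1 | 3,5-bis(methoxymethoxy)-2-(3-methylbut-2-enyl)-6-(trimethylsilyl)phenyl trifluoromethanesulfonate | CC(C)=CCc1c(OCOC)cc(OCOC)c([Si](C)(C)C)c1OS(=O)(=O)C(F)(F)F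
A3 | alternative 1 | 2-{[5-(allyloxy)-8-(methoxymethoxy)-2,2-dimethyl-7-(3-methylbut-2-enyl)-2H-chromen-6-yl]oxy}-4,6-bis(methoxymethoxy)-3-(3-methylbut-2-enyl)benzoic acid | CC(C)=CCc1c(OCOC)c2OC(C)(C)C=Cc2c(OCC=C)c1Oc1c(CC=C(C)C)c(OCOC)cc(OCOC)c1C(=O)O
A4 | alternative 2 | racemic tert-butyl 2-{[4-(2,2-dimethyl-3,4-dihydro-2H-pyran-5-yl)-4-hydroxy-2-(3-methylbut-2-enyl)-3-oxocyclobut-1-enyl]oxy}-4,6-bis(methoxymethoxy)-3-(3-methylbut-2-enyl)benzoate | CC(C)=CCC1=C(Oc2c(CC=C(C)C)c(OCOC)cc(OCOC)c2C(=O)OC(C)(C)C)C(O)(C2=COC(C)(C)CC2)C1=O
A5 | alternative 2 | tert-butyl 2-{[5,8-dihydroxy-2,2-dimethyl-7-(3-methylbut-2-enyl)chroman-6-yl]oxy}-4,6-bis(methoxymethoxy)-3-(3-methylbut-2-enyl)benzoate | CC(C)=CCc1c(O)c2OC(C)(C)CCc2c(O)c1Oc1c(CC=C(C)C)c(OCOC)cc(OCOC)c1C(=O)OC(C)(C)C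
A6 | alternative 3 | 2-{[8-hydroxy-2,2-dimethyl-7-(3-methylbut-2-enyl)-2H-chromen-6-yl]oxy}-4,6-bis(methoxymethoxy)-3-(3-methylbut-2-enyl)benzoic acid | CC(C)=CCc1c(O)c2OC(C)(C)C=Cc2cc1Oc1c(CC=C(C)C)c(OCOC)cc(OCOC)c1C(=O)O
A7 | alternative 3 | bis(methoxymethyl) ether of the target (identical with 17) | CC(C)=CCc1c(O)c2OC(C)(C)C=Cc2c2OC(=O)c3c(OCOC)cc(OCOC)c(CC=C(C)C)c3Oc12
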